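Everything rests on cutting the bond between the peroxide oxygen and C6, the quaternary carbon of the 1,2-dioxane ring (substituents: O, CH3, ring CH2, chain CH2), which has no neighbouring stereocentre to direct it. C6 is therefore drawn from the tertiary carbon of an enantiopure 2-methyl-2-alkyloxirane. In one operation a secondary C3 hydroperoxide, released in the flask from its acetone perketal, opens the protonated epoxide 6-exo with inversion: the ring closes, C6 is fixed and a CH2OH handle appears. The precursor is an alkene-free seven-carbon chain carrying the epoxide, the masked OOH and a silyl ether. The cis-fused bicyclic diene, made from (S)-limonene, is attached afterwards by Wittig olefination and diimide reduction.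

Key step: step 11

Remark: locants C1–C7 follow the acid chain (C1 future carboxyl carbon, C3 secondary peroxide carbon, C6 quaternary carbon, C7 its exocyclic carbon, C8 the CH2 on ring B). Ring A is the methylcyclohexene ring and ring B the ring with the tetrasubstituted alkene (naphthalene locants). The target is (2R,3R,6R,4aR,8aS). Olefin 38 is carried on as an E/Z mixture because its double bond is removed in the next step.

Step 1
Reactants: 1 (S)-2-methylglycidol; 2 allylmagnesium bromide
Product: 3 (R)-2-methylhex-5-ene-1,2-diol
Conditions: 2 (3 equiv), Li2CuCl4 (5 mol %), THF, −30 → 0 °C; aq work-up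
Reagents that add atoms: none
Why: Copper-catalysed Grignard opening of the 2,2-disubstituted epoxide at its unhindered CH2 leaves the tertiary C–O bond untouched, so the glycidol stereocentre passes unchanged into the future C6.

Step 2
Reactants: 3 (R)-2-methylhex-5-ene-1,2-diol
Product: 4 (R)-2-hydroxy-2-methylhex-5-en-1-yl 4-methylbenzenesulfonate
Conditions: TsCl (1.05 equiv), Et3N, Bu2SnO (2 mol %), CH2Cl2, 0 °C → rt
Reagents that add atoms: 4-toluenesulfonyl chloride, Cc1ccc(cc1)S(=O)(=O)Cl
Why: Tin-acetal-accelerated sulfonylation picks the primary hydroxyl of the 1,2-diol, and the neopentyl-type tosylate so formed is inert to external nucleophiles until it is needed for ring closure.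

Step 3
Reactants: 4 (R)-2-hydroxy-2-methylhex-5-en-1-yl 4-methylbenzenesulfonate
Product: 5 (R)-2-methyl-2-(triethylsilyloxy)hex-5-en-1-yl 4-methylbenzenesulfonate
Conditions: TESOTf, 2,6-lutidine, CH2Cl2, 0 °C
Reagents that add atoms: triethylsilyl triflate, CC[Si](CC)(CC)OS(=O)(=O)C(F)(F)F
Why: Silyl triflate silylation caps the hindered tertiary alcohol, which stores the oxirane as a latent silyl ether/tosylate pair and blocks premature epoxide or five-membered ether formation.

Step 4
Reactants: 5 (R)-2-methyl-2-(triethylsilyloxy)hex-5-en-1-yl 4-methylbenzenesulfonate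
Product: 7 (R)-2-methyl-5-oxo-2-(triethylsilyloxy)pentyl 4-methylbenzenesulfonate, via secondary ozonide 6 (not isolated)
Conditions: O3, CH2Cl2, −78 °C; PPh3, −78 °C → rt
Reagents that add atoms: ozone, [O-][O+]=O
Why: Ozonolysis with reductive work-up (Criegee mechanism) trims the terminal alkene to the C3 aldehyde and touches neither the sulfonate nor the silyl ether.

Step 5
Reactants: 7 (R)-2-methyl-5-oxo-2-(triethylsilyloxy)pentyl 4-methylbenzenesulfonate; 8 (R)-4-benzyl-3-propionyloxazolidin-2-one
Product: 10 (2R,5S,6R)-7-[(R)-4-benzyl-2-oxooxazolidin-3-yl]-5-hydroxy-2,6-dimethyl-7-oxo-2-(triethylsilyloxy)heptyl 4-methylbenzenesulfonate, via dibutylboron Z-enolate 9 (not isolated)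
Conditions: 8, Bu2BOTf, Et3N, CH2Cl2, −78 → 0 °C; 7, −78 → 0 °C; pH 7 buffer, MeOH, 30% H2O2, 0 °C
Reagents that add atoms: none
Why: In the Evans syn aldol reaction the Z boron enolate reacts through a closed chair transition state on the face left open by the benzyl group of the R auxiliary, which sets the methyl-bearing C2 and the carbinol C3 together in the syn sense.

Step 6
Reactants: 10 syn aldol imide
Product: 11 (2R,5S,6S)-5,7-dihydroxy-2,6-dimethyl-2-(triethylsilyloxy)heptyl 4-methylbenzenesulfonate
Conditions: LiBH4, MeOH (1 equiv), Et2O, 0 °C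
Reagents that add atoms: none
Why: Borohydride reduction cleaves the activated imide carbonyl to the primary alcohol without epimerisation and is too mild at this temperature to displace the neopentyl-type tosylate.

Step 7
Reactants: 11 (2R,5S,6S)-5,7-dihydroxy-2,6-dimethyl-2-(triethylsilyloxy)heptyl 4-methylbenzenesulfonate
Product: 12 (2R,5S,6S)-5-hydroxy-2,6-dimethyl-2-(triethylsilyloxy)-7-(triisopropylsilyloxy)heptyl 4-methylbenzenesulfonate
Conditions: TIPSCl (1.1 equiv), imidazole, CH2Cl2, 0 °C → rt
Reagents that add atoms: triisopropylsilyl chloride, CC(C)[Si](Cl)(C(C)C)C(C)C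
Why: Sterically governed silylation takes only the primary alcohol, and the triisopropylsilyl group is chosen because it should outlast both the short fluoride treatment of step 10 and the acid of step 11.

Step 8
Reactants: 13 2,3-dimethylbut-2-ene
Product: 15 2-methoxypropan-2-yl hydroperoxide, via acetone O-oxide 14 (not isolated)
Conditions: O3, MeOH/CH2Cl2, −78 °C; kept and used as a solution
Reagents that add atoms: ozone, [O-][O+]=O; methanol, CO
Why: Ozonolysis of a tetrasubstituted alkene in methanol (Criegee mechanism) gives a carbonyl oxide that the solvent traps as the alpha-methoxy hydroperoxide, a mono-protected form of hydrogen peroxide.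

Step 9
Reactants: 12 secondary alcohol; 15 2-methoxypropan-2-yl hydroperoxide
Product: 17 (2R,5R,6S)-5-[(2-methoxypropan-2-yl)peroxy]-2,6-dimethyl-2-(triethylsilyloxy)-7-(triisopropylsilyloxy)heptyl 4-methylbenzenesulfonate, via secondary triflate 16 (not isolated)
Conditions: Tf2O (1.1 equiv), 2,6-lutidine, CH2Cl2, −78 °C; then 15 and KOtBu (2 equiv each) in THF, −78 → 0 °C
Reagents that add atoms: none
Why: In this SN2 alkylation of a hydroperoxide the weakly basic alpha-effect peroxide anion displaces the secondary triflate with inversion (5S to 5R, the future C3), finds no epoxide to compete because that ring is still latent, and carries a perketal cap that prevents a second alkylation and keeps the OOH masked through the basic step that follows.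

Step 10
Reactants: 17 perketal tosylate
Product: 18 (R)-2-{(3R,4S)-3-[(2-methoxypropan-2-yl)peroxy]-4-methyl-5-(triisopropylsilyloxy)pentyl}-2-methyloxirane
Conditions: TBAF (1.1 equiv), THF, −20 → 0 °C
Reagents that add atoms: none
Why: Fluoride removes the triethylsilyl group far faster than the bulkier triisopropylsilyl group, and the tertiary alkoxide closes at once by 3-exo-tet Williamson displacement of the adjacent tosylate, which does not touch the C6–O bond and so retains configuration.

Step 11
Reactants: 18 perketal-masked epoxy peroxide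
Product: 20 {(3S,6R)-3-methyl-6-[(S)-1-(triisopropylsilyloxy)propan-2-yl]-1,2-dioxan-3-yl}methanol, via epoxy hydroperoxide 19 (not isolated)
Conditions: (+)-camphor-10-sulfonic acid (10 mol %), CH2Cl2 (0.01 M), H2O (2 equiv), −20 → 0 °C; NaHCO3 quench
Reagents that add atoms: none
Why: Camphorsulfonic acid first hydrolyses the acyclic perketal, by far the most acid-labile group present, to hydroperoxide 19 and then protonates the oxirane, whose tertiary C6–O bond lengthens while the terminal peroxide oxygen attacks C6 from the rear. The closest known reaction type is the acid-promoted exo opening of epoxides by tethered hydroperoxides to give 1,2-dioxanes. The 1,2-dioxane ring closes in the 6-exo-tet mode, and the competing 7-endo attack on the CH2 carbon is disfavoured both by ring size and by the location of the positive charge. The only new stereocentre, C6, is controlled by the epoxide configuration, which is transferred with inversion (R oxirane to S carbinol), while C2 and C3 are spectators. The step needs tertiary-over-primary regioselectivity and an SN2-like rather than free-cation course, which the short tether, the non-polar solvent, the low temperature and the high dilution should secure. Substrate 18 holds no alkene, free alcohol or other internal nucleophile, so only traces of water and methanol compete.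

Step 12
Reactants: 20 dioxane carbinol
Product: 21 (3S,6R)-3-methyl-6-[(S)-1-(triisopropylsilyloxy)propan-2-yl]-1,2-dioxane-3-carbaldehyde
Conditions: Dess–Martin periodinane, CH2Cl2, 0 °C → rt
Reagents that add atoms: none
Why: Dess–Martin oxidation converts the neopentyl-type carbinol under neutral conditions into an aldehyde that has no alpha hydrogen to epimerise, and it avoids the base that could fragment a beta-hydroxy peroxide.

Step 13
Reactants: 22 (S)-limonene
Product: 23 (4S)-limonene 1,2-oxide (both epoxide diastereomers)
Conditions: mCPBA (1.0 equiv), CH2Cl2, 0 °C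
Reagents that add atoms: 3-chloroperbenzoic acid, OOC(=O)c1cccc(Cl)c1
Why: Prilezhaev epoxidation prefers the more electron-rich trisubstituted ring alkene over the isopropenyl group but shows no facial preference, a deficit that the next step corrects.

Step 14
Reactants: 23 (4S)-limonene 1,2-oxide
Product: 24 (1R,2R,4S)-2-(dimethylamino)-1-methyl-4-(prop-1-en-2-yl)cyclohexan-1-ol
Conditions: 40% aq Me2NH, sealed vessel, 80 °C; acid–base extraction
Reagents that add atoms: dimethylamine, CNC
Why: Under the Fürst–Plattner rule only the diastereomer whose oxygen is cis to the isopropenyl group can undergo aminolysis by trans-diaxial opening at the secondary C2 with the side chain equatorial, so it alone becomes an acid-extractable amino alcohol and the unreactive isomer is washed away.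

Step 15
Reactants: 24 amino alcohol
Product: 26 (1R,4S)-1-methyl-4-(prop-1-en-2-yl)cyclohex-2-en-1-ol (hydroxyl cis to isopropenyl), via amine N-oxide 25 (not isolated)
Conditions: 30% H2O2, MeOH, rt; MnO2 (trace), concentrate; neat, 160 °C, reduced pressure
Reagents that add atoms: none
Why: The thermal syn elimination of the amine oxide (Cope elimination) can only run towards C3 because C1 carries no hydrogen, so the tertiary allylic alcohol results with C1 and C4 untouched.

Step 16
Reactants: 26 tertiary allylic alcohol; 27 2,2,6-trimethyl-4H-1,3-dioxin-4-one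
Product: 30 1-[(1R,6S)-3-methyl-6-(prop-1-en-2-yl)cyclohex-2-en-1-yl]propan-2-one, via allylic acetoacetate 28 (not isolated), via beta-keto acid 29 (not isolated)
Conditions: 27 (1.2 equiv), mesitylene, 130 → 165 °C
Reagents that add atoms: none
Why: In the Carroll rearrangement the acetoacetate formed under neutral conditions undergoes a suprafacial [3,3] shift on the ring face that bears the C–O bond, which is also the isopropenyl face, so the new C–C bond sets the future C4a cis to C8a, places the ring A alkene correctly, and loss of CO2 gives the methyl ketone.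

Step 17
Reactants: 30 methyl ketone
Product: 31 methyl 4-[(1R,6S)-3-methyl-6-(prop-1-en-2-yl)cyclohex-2-en-1-yl]-3-oxobutanoate
Conditions: NaH (2.2 equiv), (MeO)2CO, THF, reflux; AcOH quench
Reagents that add atoms: dimethyl carbonate, COC(=O)OC
Why: Claisen-type C-acylation under equilibrating conditions takes place at the less hindered methyl terminus and is driven by formation of the stabilised sodium enolate.

Step 18
Reactants: 31 olefinic beta-keto ester
Product: 32 methyl (4aR,8aS)-1,1,6-trimethyl-3-oxo-1,2,3,4,4a,7,8,8a-octahydronaphthalene-2-carboxylate (C2 epimers and enol)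
Conditions: SnCl4 (1.5 equiv), CH2Cl2, 0 °C → rt; aq work-up
Reagents that add atoms: none
Why: In this cationic olefin cyclisation (intramolecular tert-alkylation of a tin-chelated beta-keto ester) Markovnikov protonation of the more accessible isopropenyl group gives the tertiary cation, which the enol carbon captures to close six-membered ring B and create the gem-dimethyl carbon, with the cis fusion inherited from the two centres already set.

Step 19
Reactants: 32 bicyclic beta-keto ester
Product: 33 methyl (4aR,8aS)-1,1,6-trimethyl-3-(trifluoromethylsulfonyloxy)-1,4,4a,7,8,8a-hexahydronaphthalene-2-carboxylate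
Conditions: NaH, Et2O, 0 °C; Tf2O, −78 → 0 °C
Reagents that add atoms: triflic anhydride, O=S(=O)(OS(=O)(=O)C(F)(F)F)C(F)(F)F
Why: O-sulfonylation of the sodium enolate, which can only form between the two carbonyl groups, locks the future alkene between C2 and C3 of ring B.

Step 20
Reactants: 33 enol triflate
Product: 34 methyl (4aR,8aS)-1,1,3,6-tetramethyl-1,4,4a,7,8,8a-hexahydronaphthalene-2-carboxylate
Conditions: MeMgBr, Fe(acac)3 (5 mol %), THF/NMP, −30 °C
Reagents that add atoms: methylmagnesium bromide, C[Mg]Br
Why: Iron-catalysed Kumada-type cross-coupling of the enol triflate is faster than Grignard attack on the hindered ester and installs the methyl group on a regiochemically fixed tetrasubstituted alkene.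

Step 21
Reactants: 34 unsaturated ester
Product: 35 [(4aR,8aS)-1,1,3,6-tetramethyl-1,4,4a,7,8,8a-hexahydronaphthalen-2-yl]methanol
Conditions: iBu2AlH (2.5 equiv), CH2Cl2, −78 → 0 °C; aq potassium sodium tartrate
Reagents that add atoms: none
Why: Aluminium hydride 1,2-reduction of the conjugated ester gives the allylic alcohol and leaves both alkenes alone.

Step 22
Reactants: 35 allylic alcohol
Product: 36 {[(4aR,8aS)-1,1,3,6-tetramethyl-1,4,4a,7,8,8a-hexahydronaphthalen-2-yl]methyl}triphenylphosphonium bromide
Conditions: PPh3·HBr, MeOH, rt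
Reagents that add atoms: triphenylphosphine hydrobromide, c1ccc(cc1)[PH+](c1ccccc1)c1ccccc1.[Br-]
Why: The allylic alcohol ionises under the mild acidity of the phosphine hydrobromide and triphenylphosphine captures the allyl cation at its unhindered primary terminus (SN1-type salt formation), which keeps the tetrasubstituted alkene in place.

Step 23
Reactants: 36 allylic phosphonium bromide; 21 dioxane aldehyde
Product: 38 diene silyl ether (C7=C8 alkene, E/Z mixture), via allylic ylide 37 (not isolated)
Conditions: 36 (1.3 equiv), KN(SiMe3)2, THF, −78 → 0 °C; 21, −78 °C → rt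
Reagents that add atoms: none
Why: In the Wittig olefination the semi-stabilised allylic ylide, generated lithium-free so that no open betaine alkoxide can trigger fragmentation of the neighbouring O–O bond, adds to the non-enolisable and inductively activated aldehyde, and the alkene geometry is irrelevant.

Step 24
Reactants: 38 diene silyl ether
Product: 39 saturated-link silyl ether (C7–C8 single bond)
Conditions: KO2CN=NCO2K (excess, in portions), AcOH, MeOH/CH2Cl2, 0 °C → rt, followed to full conversion of 38
Reagents that add atoms: none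
Why: Concerted syn hydrogen transfer from diimide is governed by alkene substitution, so the 1,2-disubstituted and conjugated C7=C8 link should react ahead of the trisubstituted ring A and tetrasubstituted ring B alkenes, and the reagent does not cleave O–O bonds.

Step 25
Reactants: 39 saturated-link silyl ether
Product: 40 (2S)-2-[(3R,6R)-6-methyl-6-{2-[(4aR,8aS)-1,1,3,6-tetramethyl-1,4,4a,7,8,8a-hexahydronaphthalen-2-yl]ethyl}-1,2-dioxan-3-yl]propan-1-ol
Conditions: TBAF, AcOH (1:1), THF, 0 °C → rt
Reagents that add atoms: none
Why: Fluoride cleaves the Si–O bond, and the acetic acid buffer suppresses base-induced fragmentation of the peroxide at C3–H (Kornblum–DeLaMare type).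

Step 26
Reactants: 40 primary alcohol
Product: 41 (2R)-2-[(3R,6R)-6-methyl-6-{2-[(4aR,8aS)-1,1,3,6-tetramethyl-1,4,4a,7,8,8a-hexahydronaphthalen-2-yl]ethyl}-1,2-dioxan-3-yl]propanoic acid (target)
Conditions: TEMPO (20 mol %), (diacetoxyiodo)benzene (2.5 equiv), MeCN/H2O, rt
Reagents that add atoms: water, O
Why: Oxoammonium-mediated (TEMPO) oxidation takes the primary alcohol through the aldehyde hydrate to the acid in one flask under near-neutral conditions that should spare the alkenes, the O–O bond and the C2 stereocentre.

Compound list
1 | (S)-2-methylglycidol | C[C@@]1(CO1)CO | starting material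
2 | allylmagnesium bromide | C=CC[Mg]Br | starting material
3 | (R)-2-methylhex-5-ene-1,2-diol | C[C@@](O)(CCC=C)CO | intermediate
4 | (R)-2-hydroxy-2-methylhex-5-en-1-yl tosylate | C[C@@](O)(CCC=C)COS(=O)(=O)c1ccc(C)cc1 | intermediate
5 | (R)-2-methyl-2-(triethylsilyloxy)hex-5-en-1-yl tosylate | C[C@@](O[Si](CC)(CC)CC)(CCC=C)COS(=O)(=O)c1ccc(C)cc1 | intermediate
6 | secondary ozonide of 5 | C[C@@](O[Si](CC)(CC)CC)(CCC1OCOO1)COS(=O)(=O)c1ccc(C)cc1 | intermediate
7 | (R)-2-methyl-5-oxo-2-(triethylsilyloxy)pentyl tosylate | C[C@@](O[Si](CC)(CC)CC)(CCC=O)COS(=O)(=O)c1ccc(C)cc1 | intermediate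
8 | (R)-4-benzyl-3-propionyloxazolidin-2-one | CCC(=O)N1[C@H](Cc2ccccc2)COC1=O | starting material
9 | dibutylboron Z-enolate of 8 | C/C=C(\OB(CCCC)CCCC)N1[C@H](Cc2ccccc2)COC1=O | intermediate
10 | syn aldol imide | C[C@@](O[Si](CC)(CC)CC)(CC[C@H](O)[C@@H](C)C(=O)N1[C@H](Cc2ccccc2)COC1=O)COS(=O)(=O)c1ccc(C)cc1 | intermediate
11 | 1,3-diol | C[C@@](O[Si](CC)(CC)CC)(CC[C@H](O)[C@@H](C)CO)COS(=O)(=O)c1ccc(C)cc1 | intermediate
12 | secondary alcohol, primary TIPS ether | C[C@@](O[Si](CC)(CC)CC)(CC[C@H](O)[C@@H](C)CO[Si](C(C)C)(C(C)C)C(C)C)COS(=O)(=O)c1ccc(C)cc1 | intermediate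
13 | 2,3-dimethylbut-2-ene | CC(C)=C(C)C | starting material
14 | acetone O-oxide | CC(C)=[O+][O-] | intermediate
15 | 2-methoxypropan-2-yl hydroperoxide | COC(C)(C)OO | intermediate
16 | secondary triflate | C[C@@](O[Si](CC)(CC)CC)(CC[C@H](OS(=O)(=O)C(F)(F)F)[C@@H](C)CO[Si](C(C)C)(C(C)C)C(C)C)COS(=O)(=O)c1ccc(C)cc1 | intermediate
17 | perketal tosylate | C[C@@](O[Si](CC)(CC)CC)(CC[C@@H](OOC(C)(C)OC)[C@@H](C)CO[Si](C(C)C)(C(C)C)C(C)C)COS(=O)(=O)c1ccc(C)cc1 | intermediate
18 | perketal-masked epoxy peroxide | C[C@]1(CO1)CC[C@@H](OOC(C)(C)OC)[C@@H](C)CO[Si](C(C)C)(C(C)C)C(C)C | intermediate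
19 | epoxy hydroperoxide | C[C@]1(CO1)CC[C@@H](OO)[C@@H](C)CO[Si](C(C)C)(C(C)C)C(C)C | intermediate
20 | 1,2-dioxane carbinol | OC[C@]1(C)CC[C@H]([C@@H](C)CO[Si](C(C)C)(C(C)C)C(C)C)OO1 | intermediate
21 | 1,2-dioxane aldehyde | O=C[C@]1(C)CC[C@H]([C@@H](C)CO[Si](C(C)C)(C(C)C)C(C)C)OO1 | intermediate
22 | (S)-limonene | CC1=CC[C@@H](C(C)=C)CC1 | starting material
23 | (4S)-limonene 1,2-oxide, both epoxide diastereomers | CC12CC[C@H](C(C)=C)CC1O2 | intermediate
24 | (1R,2R,4S)-amino alcohol | C[C@@]1(O)CC[C@H](C(C)=C)C[C@H]1N(C)C | intermediate
25 | amine N-oxide | C[C@@]1(O)CC[C@H](C(C)=C)C[C@H]1[N+](C)(C)[O-] | intermediate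
26 | (1R,4S)-p-mentha-2,8-dien-1-ol | C[C@]1(O)C=C[C@@H](C(C)=C)CC1 | intermediate
27 | 2,2,6-trimethyl-4H-1,3-dioxin-4-one | CC1=CC(=O)OC(C)(C)O1 | starting material
28 | allylic acetoacetate | CC(=O)CC(=O)O[C@@]1(C)C=C[C@@H](C(C)=C)CC1 | intermediate
29 | beta-keto acid (alpha epimers) | CC1=C[C@@H](C(C(C)=O)C(=O)O)[C@@H](C(C)=C)CC1 | intermediate
30 | cis methyl ketone | CC1=C[C@@H](CC(C)=O)[C@@H](C(C)=C)CC1 | intermediate
31 | olefinic beta-keto ester | CC1=C[C@@H](CC(=O)CC(=O)OC)[C@@H](C(C)=C)CC1 | intermediate
32 | bicyclic beta-keto ester | CC1=C[C@H]2CC(=O)C(C(=O)OC)C(C)(C)[C@H]2CC1 | intermediate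
33 | enol triflate | CC1=C[C@H]2CC(OS(=O)(=O)C(F)(F)F)=C(C(=O)OC)C(C)(C)[C@H]2CC1 | intermediate
34 | tetrasubstituted unsaturated ester | CC1=C[C@H]2CC(C)=C(C(=O)OC)C(C)(C)[C@H]2CC1 | intermediate
35 | bicyclic allylic alcohol | CC1=C[C@H]2CC(C)=C(CO)C(C)(C)[C@H]2CC1 | intermediate
36 | allylic phosphonium bromide | CC1=C[C@H]2CC(C)=C(C[P+](c3ccccc3)(c3ccccc3)c3ccccc3)C(C)(C)[C@H]2CC1.[Br-] | intermediate
37 | allylic ylide | CC1=C[C@H]2CC(C)=C(C=P(c3ccccc3)(c3ccccc3)c3ccccc3)C(C)(C)[C@H]2CC1 | intermediate
38 | diene silyl ether (E/Z) | CC1=C[C@H]2CC(C)=C(C=C[C@]3(C)CC[C@H]([C@@H](C)CO[Si](C(C)C)(C(C)C)C(C)C)OO3)C(C)(C)[C@H]2CC1 | intermediate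
39 | saturated-link silyl ether | CC1=C[C@H]2CC(C)=C(CC[C@]3(C)CC[C@H]([C@@H](C)CO[Si](C(C)C)(C(C)C)C(C)C)OO3)C(C)(C)[C@H]2CC1 | intermediate
40 | primary alcohol | CC1=C[C@H]2CC(C)=C(CC[C@]3(C)CC[C@H]([C@@H](C)CO)OO3)C(C)(C)[C@H]2CC1 | intermediate
41 | CNP0122760.1 | CC1=C[C@H]2CC(C)=C(CC[C@]3(C)CC[C@H]([C@@H](C)C(=O)O)OO3)C(C)(C)[C@H]2CC1 | target

Total step count: 26 (12 in the dioxane branch including the peroxide reagent, 10 in the bicycle branch, 4 after the union).
Longest linear sequence: 15 steps (1–7, 9–12, 23–26).

Steps most likely to fail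

Step 9. Elimination of the hindered, beta-branched triflate, or participation of a neighbouring silyl ether oxygen, may outrun substitution under the anionic conditions. The fallback replaces the anion by a neutral peroxide-transfer reagent. It sets out from triflate 16 (made from 12 as before) and returns at 17. Excess (Bu3Sn)2O2 in CH2Cl2 at low temperature should transfer one peroxide oxygen with inversion to give the stannyl peroxide F1. Moist silica hydrolyses the O–Sn bond to the free secondary hydroperoxide F2. Addition of F2 to 2-methoxypropene under pyridinium tosylate catalysis then gives 17.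

Step 11. Stereochemical fidelity may be lost through a free tertiary cation. Attack may drift to the CH2 carbon, a hydride shift may rearrange the protonated oxirane, or water may capture it. The fallback exchanges the roles of the two oxygen-bearing carbons. It sets out from alcohol 12 and returns at 20.
- Mesylation (MsCl, Et3N) gives the secondary mesylate F3.
- TBAF closes the latent epoxide as in step 10 to the epoxy mesylate F4.
- Perhydrolysis with ethereal H2O2 and H3PMo12O40 opens the oxirane intermolecularly at the tertiary carbon with inversion to the tertiary beta-hydroxy hydroperoxide F5.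
- Cs2CO3 in DMF lets the peroxide anion displace the C3 mesylate 6-exo-tet with inversion.

Both centres are inverted exactly as in the main route, so the same 20 should result.

Step 18. Protonation of the ring A alkene may compete with that of the isopropenyl group. That would lead to double-bond migration or a bridged ring closure, and O-alkylation of the enol may persist. The fallback generates the cation without any proton source. It sets out from 31 and returns at 32. One equivalent of dry HCl at low temperature adds to the isopropenyl group, the more reactive alkene of limonene-type dienes, to give the tertiary chloride F6. TMSCl and Et3N convert the keto ester into the silyl enol ether F7. TiCl4 at −78 °C ionises the chloride and induces intramolecular alpha-tert-alkylation of the silyl enol ether, which releases a silyl chloride instead of acid.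

Further compounds
F1 | step 9 | stannyl peroxide | C[C@@](O[Si](CC)(CC)CC)(CC[C@@H](OO[Sn](CCCC)(CCCC)CCCC)[C@@H](C)CO[Si](C(C)C)(C(C)C)C(C)C)COS(=O)(=O)c1ccc(C)cc1
F2 | step 9 | free secondary hydroperoxide | C[C@@](O[Si](CC)(CC)CC)(CC[C@@H](OO)[C@@H](C)CO[Si](C(C)C)(C(C)C)C(C)C)COS(=O)(=O)c1ccc(C)cc1
F3 | step 11 | secondary mesylate | C[C@@](O[Si](CC)(CC)CC)(CC[C@H](OS(C)(=O)=O)[C@@H](C)CO[Si](C(C)C)(C(C)C)C(C)C)COS(=O)(=O)c1ccc(C)cc1
F4 | step 11 | epoxy mesylate | C[C@]1(CO1)CC[C@H](OS(C)(=O)=O)[C@@H](C)CO[Si](C(C)C)(C(C)C)C(C)C
F5 | step 11 | tertiary beta-hydroxy hydroperoxide | OC[C@@](C)(OO)CC[C@H](OS(C)(=O)=O)[C@@H](C)CO[Si](C(C)C)(C(C)C)C(C)C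
F6 | step 18 | tertiary chloride | CC1=C[C@@H](CC(=O)CC(=O)OC)[C@@H](C(C)(C)Cl)CC1
F7 | step 18 | silyl enol ether | CC1=C[C@@H](CC(O[Si](C)(C)C)=CC(=O)OC)[C@@H](C(C)(C)Cl)CC1
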